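**Plan**

- Carbon labels follow elemane numbering: ring C5–C10, vinyl C1=C2 and methyl C14 on C10, C4(=C15)–C3 on C5, C11(=C13)–C12 on C7. Retrosynthesis re-closes the C12 acid onto O6 as a temporary cis-fused lactone, removes the O8 ester and the C10 vinyl group (leaving a C8 ketone conjugated to C9=C10), and then cuts C8–C9 and C5–C6.
- Enabling feature: C6 and C8 are the two carbonyl-level carbons flanking C7. C6 is held as the acylal carbon of the five-membered O6–C12 butanolide ring and C8 as a thioester. C9–C10–C5–C4 is a 2-methylpenta-2,4-dienyl unit in which C9 is a vinyl nucleophile and C5 the γ-carbon of a C4=C5 allylsilane. One acylation and one SE2' attack therefore close the ring as a 3-methylcyclohex-2-enone.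
- Forward order: a bromodiene and an acetoxy-butanolide thioester are joined and cyclised in one flask. Then follow vinyl addition at C10, reduction at C8, esterification of O8, unmasking of the C11 methylene, lactone opening and desilylation.
- Stereochemistry: the menthyl acetal carbon of a 5-menthyloxybutenolide is the only ring stereocentre that is bought. C7 (trans conjugate addition), C6 (cis ring fusion), C5 (antiperiplanar SE2'), C10 (cuprate anti to the C5 side chain) and C8 (equatorial alcohol) are relayed from it. The side-chain carbinol comes from a catalytic asymmetric Morita–Baylis–Hillman reaction.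

Key step: step 12

Remark: the (5S)-5-(d-menthyloxy)butenolide is taken as a catalogue compound, and the target is taken to be isolable in its open γ-hydroxy acid form if kept cold and near neutral.

Step 1
Reactants: 1 prop-2-yn-1-ol
Product: 3 (E)-3-iodo-2-[(trimethylsilyl)methyl]prop-2-en-1-ol, via alkenylmagnesium alkoxide 2 (not isolated)
Conditions: Me3SiCH2MgCl (2.5 equiv), CuI (10 mol%), THF, reflux; then I2, –78 to 0 °C
Reagents that add atoms: (trimethylsilyl)methylmagnesium chloride C[Si](C)(C)C[Mg]Cl; iodine II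
Why: Copper-catalysed anti-carbomagnesiation of the propargylic alkoxide places magnesium cis to the CH2O group through a five-membered chelate, and iodinolysis of the alkenyl–Mg bond with retention should give the iodide with iodine cis to CH2OH.

Step 2
Reactants: 3 (E)-3-iodo-2-[(trimethylsilyl)methyl]prop-2-en-1-ol
Product: 4 tert-butyl({(E)-3-iodo-2-[(trimethylsilyl)methyl]prop-2-en-1-yl}oxy)dimethylsilane
Conditions: TBSCl, imidazole, CH2Cl2, 0 °C to rt
Reagents that add atoms: tert-butyldimethylsilyl chloride CC(C)(C)[Si](C)(C)Cl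
Why: Standard silylation of the primary allylic alcohol protects the future C3 hydroxyl through the organometallic steps.

Step 3
Reactants: 5 propyne
Product: 6 1-bromoprop-1-yne
Conditions: NBS, AgNO3 (10 mol%), acetone, 0 °C
Reagents that add atoms: N-bromosuccinimide O=C1CCC(=O)N1Br
Why: Silver-catalysed electrophilic bromination of the terminal alkyne C–H bond proceeds through the silver acetylide.

Step 4
Reactants: 6 1-bromoprop-1-yne
Product: 7 (Z)-1-bromo-2-iodoprop-1-ene
Conditions: LiI, Pd(OAc)2 (2 mol%), AcOH, rt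
Reagents that add atoms: lithium iodide [Li+].[I-]
Why: Palladium-catalysed hydroiodination of the haloalkyne (trans-iodopalladation, then protonolysis of the C–Pd bond) should place iodine on the internal carbon cis to bromine, giving the Z-1,2-dihaloalkene.

Step 5
Reactants: 4 tert-butyl({(E)-3-iodo-2-[(trimethylsilyl)methyl]prop-2-en-1-yl}oxy)dimethylsilane; 7 (Z)-1-bromo-2-iodoprop-1-ene
Product: 10 (2E,4Z)-5-bromo-1-(tert-butyldimethylsilyloxy)-4-methyl-2-[(trimethylsilyl)methyl]penta-2,4-diene, via alkenyllithium 8 (not isolated), via alkenylzinc chloride 9 (not isolated)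
Conditions: 4, t-BuLi (2.1 equiv), Et2O, –78 °C; ZnCl2, THF; then 7, Pd(PPh3)4 (3 mol%), THF, 0 °C to rt
Reagents that add atoms: none
Why: In this Negishi coupling zerovalent palladium inserts into the C–I bond of 7 much faster than into its C–Br bond and both alkenyl partners couple with retention, so the diene should form with bromine cis to the new C5–C10 bond and keep the bromide for the key step.

Step 6
Reactants: 11 (5S)-5-[(1S,2R,5S)-menthyloxy]furan-2(5H)-one
Product: 13 (3R,4S,5S)-3-(hydroxymethyl)-5-[(1S,2R,5S)-menthyloxy]-4-[tris(methylsulfanyl)methyl]oxolan-2-one, via lithium enolate 12 (not isolated)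
Conditions: HC(SMe)3, n-BuLi, THF, –78 °C; 11; then CH2O (gas), –78 °C; aq. NH4Cl
Reagents that add atoms: tris(methylsulfanyl)methane CSC(SC)SC; formaldehyde C=O
Why: Tris(methylsulfanyl)methyllithium, a carboxyl anion equivalent, should add in conjugate fashion trans to the menthyloxy group (setting C7), and lithium enolate 12 is trapped by formaldehyde trans to the new substituent in a tandem Michael–aldol reaction that installs the future C13 as a hydroxymethyl group.

Step 7
Reactants: 13 (3R,4S,5S)-3-(hydroxymethyl)-5-[(1S,2R,5S)-menthyloxy]-4-[tris(methylsulfanyl)methyl]oxolan-2-one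
Product: 14 S-methyl (2S,3S,4R)-4-(hydroxymethyl)-2-[(1S,2R,5S)-menthyloxy]-5-oxooxolane-3-carbothioate
Conditions: HgO, BF3·OEt2, THF/H2O, 0 °C to rt
Reagents that add atoms: HgO O=[Hg]
Why: Thiophilic hydrolysis of the orthothioester stops at the S-methyl thioester, which becomes the acyl donor for C8.

Step 8
Reactants: 14 S-methyl (2S,3S,4R)-4-(hydroxymethyl)-2-[(1S,2R,5S)-menthyloxy]-5-oxooxolane-3-carbothioate
Product: 15 S-methyl (2S,3S,4R)-2-acetoxy-4-(acetoxymethyl)-5-oxooxolane-3-carbothioate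
Conditions: Ac2O, AcOH, H2SO4 (cat.), 0 °C to rt
Reagents that add atoms: acetic anhydride CC(=O)OC(C)=O
Why: Acid-catalysed acetolysis exchanges the menthyloxy group of the lactone acetal for acetoxy (the auxiliary leaves as its acetate) and acetylates the primary alcohol, giving an acylal with an exocyclic acetate leaving group and a β-acetoxymethyl group as a latent α-methylene; the anomeric configuration is irrelevant because this carbon is ionised in step 12.

Step 9
Reactants: 16 (tert-butyldimethylsilyloxy)acetaldehyde; 17 1,1,1,3,3,3-hexafluoropropan-2-yl acrylate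
Product: 18 1,1,1,3,3,3-hexafluoropropan-2-yl (3R)-4-(tert-butyldimethylsilyloxy)-3-hydroxy-2-methylidenebutanoate
Conditions: α-isocupreine (10 mol%), DMF, –55 °C
Reagents that add atoms: none
Why: The asymmetric Morita–Baylis–Hillman reaction of the activated acrylate under α-isocupreine catalysis (the pseudoenantiomer of β-isocupreidine) should deliver the R carbinol through the hydrogen-bonded betaine–aldehyde assembly.

Step 10
Reactants: 18 1,1,1,3,3,3-hexafluoropropan-2-yl (3R)-4-(tert-butyldimethylsilyloxy)-3-hydroxy-2-methylidenebutanoate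
Product: 19 1,1,1,3,3,3-hexafluoropropan-2-yl (3R)-3,4-bis(tert-butyldimethylsilyloxy)-2-methylidenebutanoate
Conditions: TBSOTf, 2,6-lutidine, CH2Cl2, –78 °C
Reagents that add atoms: tert-butyldimethylsilyl trifluoromethanesulfonate CC(C)(C)[Si](C)(C)OS(=O)(=O)C(F)(F)F
Why: Silylation of the secondary allylic alcohol blocks cyclisation of the 4-oxygen onto the activated ester and protects the diol to the end.

Step 11
Reactants: 19 1,1,1,3,3,3-hexafluoropropan-2-yl (3R)-3,4-bis(tert-butyldimethylsilyloxy)-2-methylidenebutanoate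
Product: 20 (3R)-3,4-bis(tert-butyldimethylsilyloxy)-2-methylidenebutanoic acid
Conditions: LiOH, THF/H2O, 0 °C; then aq. HCl to pH 3
Reagents that add atoms: lithium hydroxide [Li+].[OH-]
Why: The electron-poor hexafluoroisopropyl ester is cleaved by hydroxide under mild conditions that should leave the silyl ethers and the acrylate intact.

Step 12
Reactants: 10 (2E,4Z)-5-bromo-1-(tert-butyldimethylsilyloxy)-4-methyl-2-[(trimethylsilyl)methyl]penta-2,4-diene; 15 S-methyl (2S,3S,4R)-2-acetoxy-4-(acetoxymethyl)-5-oxooxolane-3-carbothioate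
Product: 24 [(3R,3aS,7S,7aS)-7-[3-(tert-butyldimethylsilyloxy)prop-1-en-2-yl]-6-methyl-2,4-dioxo-2,3,3a,4,7,7a-hexahydro-1-benzofuran-3-yl]methyl acetate, via dienyllithium 21 (not isolated), via dienylzinc chloride 22 (not isolated), via dienone 23 (not isolated)
Conditions: 10, t-BuLi (2.1 equiv), Et2O, –78 °C; ZnCl2, THF; 15, PdCl2(PPh3)2 (5 mol%), toluene, 0 °C to rt; then BF3·OEt2 (4 equiv), CH2Cl2, –40 to 0 °C
Reagents that add atoms: none
Why: Bromine–lithium exchange and transmetalation convert 10 into dienylzinc chloride 22, which undergoes a Pd-catalysed Fukuyama acylation with thioester 15 (bond C8–C9, with retention of the Z geometry) to give dienone 23; BF3 then ionises the exocyclic anomeric acetate of the acylal to a five-membered acyloxycarbenium ion, which C5, the γ-carbon of the C4=C5 allylsilane, attacks in an intramolecular Hosomi–Sakurai (SE2') reaction (bond C5–C6) with loss of the silyl group and formation of the C4=C15 methylene. The closest known reaction types are the thioester–organozinc ketone synthesis and the Lewis-acid allylation of 5-acyloxy butanolides, run here in one flask as a formal [3+3] annulation. The carbocycle closes by a 6-exo-trig attack on the oxocarbenium carbon, in which both the C6=O+ bond and the nucleophilic C4=C5 bond stay outside the new cyclohexenone ring. C6 is set by the tether, since the four-atom chain from C7 can reach the planar cation only on its own face and the lactone therefore ends cis-fused (C6–O cis to C7–C11); C5 is set by an antiperiplanar SE2' geometry in a half-chair whose allyl group is pseudoaxial to avoid A(1,2) strain with the C10 methyl, which places the C5 side chain trans to C6–O. The step needs acylation at the thioester in preference to the lactone and acetate carbonyls, which oxidative addition of zerovalent palladium into the C–S bond secures; exocyclic ionisation of the acylal, which the acetate leaving group and re-closure of any ring-opened ion favour; and attack through C5 and not C9, which β-silyl stabilisation of the developing C4 cation secures.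

Step 13
Reactants: 24 [(3R,3aS,7S,7aS)-7-[3-(tert-butyldimethylsilyloxy)prop-1-en-2-yl]-6-methyl-2,4-dioxo-2,3,3a,4,7,7a-hexahydro-1-benzofuran-3-yl]methyl acetate
Product: 26 [(3R,3aS,6R,7S,7aS)-6-ethenyl-7-[3-(tert-butyldimethylsilyloxy)prop-1-en-2-yl]-6-methyl-2,4-dioxooctahydro-1-benzofuran-3-yl]methyl acetate, via silyl enol ether 25 (not isolated)
Conditions: vinylmagnesium bromide, CuBr·SMe2 (20 mol%), Me3SiCl, THF, –78 °C; then 1 M HCl, THF, 0 °C
Reagents that add atoms: vinylmagnesium bromide C=C[Mg]Br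
Why: Copper-catalysed, Me3SiCl-accelerated conjugate addition to the β-methyl enone should occur anti to the adjacent pseudoaxial C5 side chain, so that the new quaternary C10 carries vinyl trans and methyl cis to that side chain, and acid hydrolysis of silyl enol ether 25 gives the ketone.

Step 14
Reactants: 26 [(3R,3aS,6R,7S,7aS)-6-ethenyl-7-[3-(tert-butyldimethylsilyloxy)prop-1-en-2-yl]-6-methyl-2,4-dioxooctahydro-1-benzofuran-3-yl]methyl acetate
Product: 27 [(3R,3aR,4R,6R,7S,7aS)-6-ethenyl-4-hydroxy-7-[3-(tert-butyldimethylsilyloxy)prop-1-en-2-yl]-6-methyl-2-oxooctahydro-1-benzofuran-3-yl]methyl acetate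
Conditions: SmI2, H2O, THF, 0 °C
Reagents that add atoms: none
Why: Single-electron reduction by divalent samarium in wet THF passes through a ketyl that is protonated under thermodynamic control, so the equatorial C8 alcohol (cis to C7–C11, trans to the axial C10 methyl with which the axial epimer would be syn-diaxial) should predominate, while the γ-lactone and the acetate are not reduced under these amine-free conditions.

Step 15
Reactants: 27 [(3R,3aR,4R,6R,7S,7aS)-6-ethenyl-4-hydroxy-7-[3-(tert-butyldimethylsilyloxy)prop-1-en-2-yl]-6-methyl-2-oxooctahydro-1-benzofuran-3-yl]methyl acetate; 20 (3R)-3,4-bis(tert-butyldimethylsilyloxy)-2-methylidenebutanoic acid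
Product: 29 (3R,3aR,4R,6R,7S,7aS)-3-(acetoxymethyl)-6-ethenyl-7-[3-(tert-butyldimethylsilyloxy)prop-1-en-2-yl]-6-methyl-2-oxooctahydro-1-benzofuran-4-yl (3R)-3,4-bis(tert-butyldimethylsilyloxy)-2-methylidenebutanoate, via mixed anhydride 28 (not isolated)
Conditions: 20, 2,4,6-trichlorobenzoyl chloride, Et3N, THF, rt; then 27, DMAP, toluene, rt
Reagents that add atoms: none
Why: Yamaguchi esterification through mixed anhydride 28 should acylate the equatorial secondary C8 alcohol with the α-substituted acrylic acid without touching any stereocentre.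

Step 16
Reactants: 29 (3R,3aR,4R,6R,7S,7aS)-3-(acetoxymethyl)-6-ethenyl-7-[3-(tert-butyldimethylsilyloxy)prop-1-en-2-yl]-6-methyl-2-oxooctahydro-1-benzofuran-4-yl (3R)-3,4-bis(tert-butyldimethylsilyloxy)-2-methylidenebutanoate
Product: 30 (3aR,4R,6R,7S,7aS)-6-ethenyl-7-[3-(tert-butyldimethylsilyloxy)prop-1-en-2-yl]-6-methyl-3-methylidene-2-oxooctahydro-1-benzofuran-4-yl (3R)-3,4-bis(tert-butyldimethylsilyloxy)-2-methylidenebutanoate
Conditions: DBU, CH2Cl2, 0 °C
Reagents that add atoms: none
Why: DBU removes the lactone α-proton and acetate is expelled (E1cB), unveiling the α-methylene lactone that was carried as its β-acetoxymethyl precursor through the organometallic and reductive steps.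

Step 17
Reactants: 30 (3aR,4R,6R,7S,7aS)-6-ethenyl-7-[3-(tert-butyldimethylsilyloxy)prop-1-en-2-yl]-6-methyl-3-methylidene-2-oxooctahydro-1-benzofuran-4-yl (3R)-3,4-bis(tert-butyldimethylsilyloxy)-2-methylidenebutanoate
Product: 31 2-[(1S,2S,3S,4R,6R)-6-{[(3R)-3,4-bis(tert-butyldimethylsilyloxy)-2-methylidenebutanoyl]oxy}-3-[3-(tert-butyldimethylsilyloxy)prop-1-en-2-yl]-4-ethenyl-2-hydroxy-4-methylcyclohexyl]prop-2-enoic acid
Conditions: LiOH (1.2 equiv), THF/H2O (3:1), 0 °C; then aq. HCl to pH 5, 0 °C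
Reagents that add atoms: lithium hydroxide [Li+].[OH-]
Why: Hydroxide should attack the strained, unhindered α-methylene-γ-lactone carbonyl much faster than the α-branched acrylate ester of the hindered secondary C8 alcohol, so saponification with about one equivalent of base and cold acidification should release the C12 acid and the C6 alcohol selectively.

Step 18
Reactants: 31 2-[(1S,2S,3S,4R,6R)-6-{[(3R)-3,4-bis(tert-butyldimethylsilyloxy)-2-methylidenebutanoyl]oxy}-3-[3-(tert-butyldimethylsilyloxy)prop-1-en-2-yl]-4-ethenyl-2-hydroxy-4-methylcyclohexyl]prop-2-enoic acid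
Product: 32 2-[(1S,2S,3S,4R,6R)-6-{[(3R)-3,4-dihydroxy-2-methylidenebutanoyl]oxy}-4-ethenyl-2-hydroxy-3-(3-hydroxyprop-1-en-2-yl)-4-methylcyclohexyl]prop-2-enoic acid
Conditions: HF·pyridine, pyridine, THF, 0 °C to rt
Reagents that add atoms: none
Why: Buffered HF·pyridine should cleave the three silyl ethers under non-basic conditions that avoid acyl migration and cyclisation of the dihydroxybutanoate side chain, the cold pyridine-rich medium slowing relactonisation of the γ-hydroxy acid.

**Compound list**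

1 | prop-2-yn-1-ol | C#CCO | starting material
2 | chloromagnesium (E)-3-(chloromagnesio)-2-[(trimethylsilyl)methyl]prop-2-en-1-olate | Cl[Mg]/C=C(\CO[Mg]Cl)C[Si](C)(C)C | intermediate
3 | (E)-3-iodo-2-[(trimethylsilyl)methyl]prop-2-en-1-ol | I/C=C(\CO)C[Si](C)(C)C | intermediate
4 | tert-butyl({(E)-3-iodo-2-[(trimethylsilyl)methyl]prop-2-en-1-yl}oxy)dimethylsilane | I/C=C(\CO[Si](C)(C)C(C)(C)C)C[Si](C)(C)C | intermediate
5 | propyne | CC#C | starting material
6 | 1-bromoprop-1-yne | CC#CBr | intermediate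
7 | (Z)-1-bromo-2-iodoprop-1-ene | Br/C=C(C)\I | intermediate
8 | (E)-{3-(tert-butyldimethylsilyloxy)-2-[(trimethylsilyl)methyl]prop-1-en-1-yl}lithium | [Li]/C=C(\CO[Si](C)(C)C(C)(C)C)C[Si](C)(C)C | intermediate
9 | (E)-{3-(tert-butyldimethylsilyloxy)-2-[(trimethylsilyl)methyl]prop-1-en-1-yl}zinc chloride | Cl[Zn]/C=C(\CO[Si](C)(C)C(C)(C)C)C[Si](C)(C)C | intermediate
10 | (2E,4Z)-5-bromo-1-(tert-butyldimethylsilyloxy)-4-methyl-2-[(trimethylsilyl)methyl]penta-2,4-diene | Br/C=C(C)\C=C(/CO[Si](C)(C)C(C)(C)C)C[Si](C)(C)C | intermediate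
11 | (5S)-5-[(1S,2R,5S)-menthyloxy]furan-2(5H)-one | O=C1C=C[C@H](O1)O[C@H]2C[C@@H](C)CC[C@@H]2C(C)C | starting material
12 | lithium enolate of the 4,5-trans conjugate adduct of 11 | CSC(SC)(SC)[C@H]1C=C(O[Li])O[C@@H]1O[C@H]2C[C@@H](C)CC[C@@H]2C(C)C | intermediate
13 | (3R,4S,5S)-3-(hydroxymethyl)-5-[(1S,2R,5S)-menthyloxy]-4-[tris(methylsulfanyl)methyl]oxolan-2-one (3,4-trans, 4,5-trans) | CSC(SC)(SC)[C@H]1[C@H](CO)C(=O)O[C@@H]1O[C@H]2C[C@@H](C)CC[C@@H]2C(C)C | intermediate
14 | S-methyl (2S,3S,4R)-4-(hydroxymethyl)-2-[(1S,2R,5S)-menthyloxy]-5-oxooxolane-3-carbothioate | CSC(=O)[C@H]1[C@H](CO)C(=O)O[C@@H]1O[C@H]2C[C@@H](C)CC[C@@H]2C(C)C | intermediate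
15 | S-methyl (2S,3S,4R)-2-acetoxy-4-(acetoxymethyl)-5-oxooxolane-3-carbothioate (trans anomer drawn) | CSC(=O)[C@H]1[C@H](COC(C)=O)C(=O)O[C@@H]1OC(C)=O | intermediate
16 | (tert-butyldimethylsilyloxy)acetaldehyde | O=CCO[Si](C)(C)C(C)(C)C | starting material
17 | 1,1,1,3,3,3-hexafluoropropan-2-yl acrylate | C=CC(=O)OC(C(F)(F)F)C(F)(F)F | starting material
18 | 1,1,1,3,3,3-hexafluoropropan-2-yl (3R)-4-(tert-butyldimethylsilyloxy)-3-hydroxy-2-methylidenebutanoate | C=C(C(=O)OC(C(F)(F)F)C(F)(F)F)[C@@H](O)CO[Si](C)(C)C(C)(C)C | intermediate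
19 | 1,1,1,3,3,3-hexafluoropropan-2-yl (3R)-3,4-bis(tert-butyldimethylsilyloxy)-2-methylidenebutanoate | C=C(C(=O)OC(C(F)(F)F)C(F)(F)F)[C@@H](O[Si](C)(C)C(C)(C)C)CO[Si](C)(C)C(C)(C)C | intermediate
20 | (3R)-3,4-bis(tert-butyldimethylsilyloxy)-2-methylidenebutanoic acid | C=C(C(=O)O)[C@@H](O[Si](C)(C)C(C)(C)C)CO[Si](C)(C)C(C)(C)C | intermediate
21 | {(1Z,3E)-5-(tert-butyldimethylsilyloxy)-2-methyl-4-[(trimethylsilyl)methyl]penta-1,3-dien-1-yl}lithium | [Li]/C=C(C)\C=C(/CO[Si](C)(C)C(C)(C)C)C[Si](C)(C)C | intermediate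
22 | {(1Z,3E)-5-(tert-butyldimethylsilyloxy)-2-methyl-4-[(trimethylsilyl)methyl]penta-1,3-dien-1-yl}zinc chloride | Cl[Zn]/C=C(C)\C=C(/CO[Si](C)(C)C(C)(C)C)C[Si](C)(C)C | intermediate
23 | (3R,4S,5S)-5-acetoxy-3-(acetoxymethyl)-4-[(2Z,4E)-6-(tert-butyldimethylsilyloxy)-3-methyl-5-[(trimethylsilyl)methyl]hexa-2,4-dienoyl]oxolan-2-one | O=C(/C=C(C)\C=C(/CO[Si](C)(C)C(C)(C)C)C[Si](C)(C)C)[C@H]1[C@H](COC(C)=O)C(=O)O[C@@H]1OC(C)=O | intermediate
24 | [(3R,3aS,7S,7aS)-7-[3-(tert-butyldimethylsilyloxy)prop-1-en-2-yl]-6-methyl-2,4-dioxo-2,3,3a,4,7,7a-hexahydro-1-benzofuran-3-yl]methyl acetate (cis-fused; C7 side chain trans to the ring oxygen) | CC1=CC(=O)[C@@H]([C@H](COC(C)=O)C(=O)O2)[C@@H]2[C@@H]1C(=C)CO[Si](C)(C)C(C)(C)C | intermediate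
25 | trimethylsilyl enol ether of 26 (C4=C5 double bond, 4-trimethylsilyloxy, benzofuran numbering) | C=C[C@@]1(C)C=C(O[Si](C)(C)C)[C@@H]([C@H](COC(C)=O)C(=O)O2)[C@@H]2[C@@H]1C(=C)CO[Si](C)(C)C(C)(C)C | intermediate
26 | [(3R,3aS,6R,7S,7aS)-6-ethenyl-7-[3-(tert-butyldimethylsilyloxy)prop-1-en-2-yl]-6-methyl-2,4-dioxooctahydro-1-benzofuran-3-yl]methyl acetate | C=C[C@@]1(C)CC(=O)[C@@H]([C@H](COC(C)=O)C(=O)O2)[C@@H]2[C@@H]1C(=C)CO[Si](C)(C)C(C)(C)C | intermediate
27 | [(3R,3aR,4R,6R,7S,7aS)-6-ethenyl-4-hydroxy-7-[3-(tert-butyldimethylsilyloxy)prop-1-en-2-yl]-6-methyl-2-oxooctahydro-1-benzofuran-3-yl]methyl acetate | C=C[C@@]1(C)C[C@@H](O)[C@@H]([C@H](COC(C)=O)C(=O)O2)[C@@H]2[C@@H]1C(=C)CO[Si](C)(C)C(C)(C)C | intermediate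
28 | (3R)-3,4-bis(tert-butyldimethylsilyloxy)-2-methylidenebutanoic 2,4,6-trichlorobenzoic anhydride | C=C(C(=O)OC(=O)c1c(Cl)cc(Cl)cc1Cl)[C@@H](O[Si](C)(C)C(C)(C)C)CO[Si](C)(C)C(C)(C)C | intermediate
29 | (3R,3aR,4R,6R,7S,7aS)-3-(acetoxymethyl)-6-ethenyl-7-[3-(tert-butyldimethylsilyloxy)prop-1-en-2-yl]-6-methyl-2-oxooctahydro-1-benzofuran-4-yl (3R)-3,4-bis(tert-butyldimethylsilyloxy)-2-methylidenebutanoate | C=C[C@@]1(C)C[C@@H](OC(=O)C(=C)[C@@H](O[Si](C)(C)C(C)(C)C)CO[Si](C)(C)C(C)(C)C)[C@@H]([C@H](COC(C)=O)C(=O)O2)[C@@H]2[C@@H]1C(=C)CO[Si](C)(C)C(C)(C)C | intermediate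
30 | (3aR,4R,6R,7S,7aS)-6-ethenyl-7-[3-(tert-butyldimethylsilyloxy)prop-1-en-2-yl]-6-methyl-3-methylidene-2-oxooctahydro-1-benzofuran-4-yl (3R)-3,4-bis(tert-butyldimethylsilyloxy)-2-methylidenebutanoate | C=C[C@@]1(C)C[C@@H](OC(=O)C(=C)[C@@H](O[Si](C)(C)C(C)(C)C)CO[Si](C)(C)C(C)(C)C)[C@@H](C(=C)C(=O)O2)[C@@H]2[C@@H]1C(=C)CO[Si](C)(C)C(C)(C)C | intermediate
31 | 2-[(1S,2S,3S,4R,6R)-6-{[(3R)-3,4-bis(tert-butyldimethylsilyloxy)-2-methylidenebutanoyl]oxy}-3-[3-(tert-butyldimethylsilyloxy)prop-1-en-2-yl]-4-ethenyl-2-hydroxy-4-methylcyclohexyl]prop-2-enoic acid | C=C[C@@]1(C)C[C@@H](OC(=O)C(=C)[C@@H](O[Si](C)(C)C(C)(C)C)CO[Si](C)(C)C(C)(C)C)[C@@H](C(=C)C(=O)O)[C@@H](O)[C@@H]1C(=C)CO[Si](C)(C)C(C)(C)C | intermediate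
32 | 2-[(1S,2S,3S,4R,6R)-6-{[(3R)-3,4-dihydroxy-2-methylidenebutanoyl]oxy}-4-ethenyl-2-hydroxy-3-(3-hydroxyprop-1-en-2-yl)-4-methylcyclohexyl]prop-2-enoic acid | C=C[C@@]1(C)C[C@@H](OC(=O)C(=C)[C@@H](O)CO)[C@@H](C(=C)C(=O)O)[C@@H](O)[C@@H]1C(=C)CO | target

**Totals and risks**

Total step count: 18. Longest linear sequence: 10 steps (steps 6, 7, 8 and 12 to 18; the branches through steps 1, 2, 5 or 3, 4, 5 are equally long).

The three steps most likely to fail:

Step 12. The one-flask sequence may stall after the acylation. The acylal may ionise with ring opening instead of losing the exocyclic acetate, the boron-complexed dienone may close through its own pentadienyl cation, or the conjugated allylsilane may be protodesilylated before it attacks. In that case the two bonds would be made in separate operations with a different cation precursor, setting out from 10 and 15 and returning at 24. The Pd-catalysed acylation is run alone and dienone 23 is isolated. Me3SiBr in CH2Cl2 at 0 °C exchanges the anomeric acetate for bromide to give the lactone pseudo-bromide F1. AgOSO2CF3 with 2,6-di-tert-butylpyridine in CH2Cl2 at –78 °C then abstracts bromide, so that the cyclic acyloxycarbenium ion is generated by halide abstraction under non-equilibrating conditions, and the intramolecular Hosomi–Sakurai reaction gives 24.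

Step 14. The facial selectivity of the ketone reduction may be poor, or the ketyl may be diverted onto a neighbouring alkene.

Step 17. The saponification may lose chemoselectivity through competing cleavage of the C8 ester, acyl migration from O8 to the liberated O6 alkoxide, or relactonisation on acidification. The fallback opens the lactone before the side chain is attached, setting out from 27 and returning at 32. O8 is capped as the triethylsilyl ether F2 (Et3SiOTf, 2,6-lutidine). LiOH in THF/H2O both eliminates acetic acid and opens the lactone, and the resulting salt is silylated in the same flask (TBSOTf, 2,6-lutidine; K2CO3/MeOH work-up) to give the O6-silylated acid F3. Esterification with 2-(trimethylsilyl)ethanol (EDC, DMAP) gives the ester F4. HF·pyridine/pyridine at 0 °C removes only the triethylsilyl group to give the hydroxy ester F5. Yamaguchi acylation with acid 20 through anhydride 28 gives the diester F6. Tris(dimethylamino)sulfonium difluorotrimethylsilicate in DMF then removes the 2-(trimethylsilyl)ethyl ester and all silyl ethers in one operation to give 32.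

Further compounds
F1 | step 12 | (3R,4R,5R)-3-(acetoxymethyl)-5-bromo-4-[(2Z,4E)-6-(tert-butyldimethylsilyloxy)-3-methyl-5-[(trimethylsilyl)methyl]hexa-2,4-dienoyl]oxolan-2-one | O=C(/C=C(C)\C=C(/CO[Si](C)(C)C(C)(C)C)C[Si](C)(C)C)[C@H]1[C@H](COC(C)=O)C(=O)O[C@@H]1Br
F2 | step 17 | 4-O-triethylsilyl ether of 27 | C=C[C@@]1(C)C[C@@H](O[Si](CC)(CC)CC)[C@@H]([C@H](COC(C)=O)C(=O)O2)[C@@H]2[C@@H]1C(=C)CO[Si](C)(C)C(C)(C)C
F3 | step 17 | 2-[(1R,2S,3S,4R,6R)-2-(tert-butyldimethylsilyloxy)-3-[3-(tert-butyldimethylsilyloxy)prop-1-en-2-yl]-4-ethenyl-4-methyl-6-(triethylsilyloxy)cyclohexyl]prop-2-enoic acid | C=C[C@@]1(C)C[C@@H](O[Si](CC)(CC)CC)[C@@H](C(=C)C(=O)O)[C@@H](O[Si](C)(C)C(C)(C)C)[C@@H]1C(=C)CO[Si](C)(C)C(C)(C)C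
F4 | step 17 | 2-(trimethylsilyl)ethyl ester of F3 | C=C[C@@]1(C)C[C@@H](O[Si](CC)(CC)CC)[C@@H](C(=C)C(=O)OCC[Si](C)(C)C)[C@@H](O[Si](C)(C)C(C)(C)C)[C@@H]1C(=C)CO[Si](C)(C)C(C)(C)C
F5 | step 17 | F4 with the triethylsilyl ether cleaved (free C6 hydroxyl, cyclohexane numbering) | C=C[C@@]1(C)C[C@@H](O)[C@@H](C(=C)C(=O)OCC[Si](C)(C)C)[C@@H](O[Si](C)(C)C(C)(C)C)[C@@H]1C(=C)CO[Si](C)(C)C(C)(C)C
F6 | step 17 | (3R)-3,4-bis(tert-butyldimethylsilyloxy)-2-methylidenebutanoate ester of F5 | C=C[C@@]1(C)C[C@@H](OC(=O)C(=C)[C@@H](O[Si](C)(C)C(C)(C)C)CO[Si](C)(C)C(C)(C)C)[C@@H](C(=C)C(=O)OCC[Si](C)(C)C)[C@@H](O[Si](C)(C)C(C)(C)C)[C@@H]1C(=C)CO[Si](C)(C)C(C)(C)C
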